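The cyclopentenone ring (C1 to C5) is opened at C2–C3. Atoms are numbered C1 (quaternary, bearing OMe and ester carbon C9), C2, C3, C4 (ketone), C5 and C6 (cinnamoyl enol carbon). The feature exploited is that C1, the only stereocentre, bears two carboxyl-level carbons, C9 and the enol-ether carbon C2, so it can be a prochiral methoxymalonate carbon with two enantiotopic methyl esters. In one operation the C3 terminus of a diketone dianion acylates one of them, forming C2–C3, closing the five-membered ring and setting C1. Precursor 8 is an acyclic dimethyl methoxymalonate whose C5 already carries the methoxyacetyl (C3, C4) and cinnamoyl (C6) groups.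

Key step: step 4

Remarks and assumptions on the chemistry

- Configuration planned for: C1 of the target is (S); the exocyclic enol double bond C5=C6 is (Z), with O6–H hydrogen-bonded to the C4 carbonyl; the styryl double bond is (E).
- Precursor 8 is written as its chelated C6 enol. As a 2-tert-alkyl-1,3-diketone it is expected to exist largely as the C5–H diketo tautomer, in which C5 is stereogenic (racemic). Both tautomers give the same C5-deprotonated anion, and only there is C1 truly prochiral, so the key step is run from the preformed dianion.
- A single metal held between O4 and O6 would lie on the side of C5 opposite to C1, too far from the esters to tell them apart. The key step therefore uses one ligated lithium per enolate oxygen.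
- Assumption: the sense of induction of a ligand-controlled closure of this kind cannot be predicted with certainty. The route is written for whichever enantiomer of the diether delivers (1S)-10.
- All oxygen-bound alkyl groups are methyl, so ester exchange by the methoxide liberated in steps 1 and 4 is degenerate.

Step 1
Reactants: 1 benzalacetone; 2 methyl methoxyacetate
Product: 4 (5E)-1-methoxy-6-phenylhex-5-ene-2,4-dione, via lithium enolate of benzalacetone 3 (not isolated)
Conditions: LiN(SiMe3)2 (2.1 equiv), THF, −78 °C; then 2 (1.1 equiv), −78 to 0 °C; aq. HCl
Reagents that add atoms: none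
Why: Crossed Claisen condensation, in which benzalacetone has a single enolisable position, its kinetic lithium enolate 3 is acylated by the activated alpha-alkoxy ester at low temperature, and the second equivalent of base stores 4 as its diketonate, which stops double acylation and Michael self-condensation.

Step 2
Reactants: 4 (5E)-1-methoxy-6-phenylhex-5-ene-2,4-dione; 5 dimethyl ketomalonate
Product: 7 dimethyl 2-[(5E)-1-methoxy-2,4-dioxo-6-phenylhex-5-en-3-ylidene]propanedioate, via titanium-bound carbinol 6 (not isolated)
Conditions: TiCl4 (2 equiv), pyridine (4 equiv), THF, 0 °C to rt; crude product used directly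
Reagents that add atoms: none
Why: Knoevenagel condensation in its TiCl4/pyridine variant, in which the titanium diketonate of 4 adds through C5 to the highly electrophilic keto group of 5 and the titanium-bound tertiary alkoxide of 6 is expelled by E1cB because C5–H lies between two ketones; the new double bond has no geometry, since C1 carries two identical esters.

Step 3
Reactants: 7 dimethyl 2-[(5E)-1-methoxy-2,4-dioxo-6-phenylhex-5-en-3-ylidene]propanedioate
Product: 8 dimethyl 2-methoxy-2-[(5E)-1-methoxy-2,4-dioxo-6-phenylhex-5-en-3-yl]propanedioate
Conditions: MeOH, Et3N (cat.), 0 °C to rt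
Reagents that add atoms: methanol, CO
Why: Base-catalysed oxa-Michael addition, in which methanol adds to C1, the alkene carbon beta to both ketones, because only this mode gives the diketone-stabilised C5 anion, and the strong electrophilicity of the tetra-acceptor alkene should place the equilibrium on the side of 8; no stereocentre is fixed, as C1 still carries two identical esters.

Step 4
Reactants: 8 dimethyl 2-methoxy-2-[(5E)-1-methoxy-2,4-dioxo-6-phenylhex-5-en-3-yl]propanedioate
Product: 10 methyl (1S,5Z)-2-hydroxy-5-[(2E)-1-hydroxy-3-phenylprop-2-en-1-ylidene]-1,3-dimethoxy-4-oxocyclopent-2-ene-1-carboxylate, via dilithium dienediolate 9 (not isolated)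
Conditions: LiN(i-Pr)2 (2.2 equiv), threo-1,2-dimethoxy-1,2-diphenylethane (2.5 equiv, antipode giving the drawn configuration at C1), toluene, −78 to −40 °C; aq. HCl
Reagents that add atoms: none
Why: Proposed new method: two equivalents of amide remove first the C5 proton and then a C3 proton, and in dienediolate 9 the C3 terminus adds to the carbonyl of one C1 ester, methoxide leaves, and that methoxide removes the new doubly activated C3–H, so the closure ends in a stabilised dianion and cannot revert. The closest known reaction types are the terminal C-acylation of 1,3-diketone dianions by esters, the base-mediated cyclisation of 4-oxo esters to cyclopentane-1,3-diones, and enantioselective additions of lithium enolates that carry a chiral 1,2-diether ligand on lithium. The five-membered ring closes in the 5-(enolendo)-exo-trig mode, which is formally disfavoured but should be feasible because 9 is twisted about C4–C5 by the quaternary C1 and because the alpha-methoxy malonate esters are unusually electrophilic and presented twice. The C1 stereocentre arises by group selection between the two enantiotopic esters under control of the chiral diether: the lithium on O6, turned toward C1 to avoid allylic 1,3-strain with the styryl group, is chelated by the C1 methoxy oxygen, which fixes that methoxy in the enolate plane with one ester above and one below, and the twofold-symmetric ligand on this lithium leaves only one of them open to the C4–C5 twist that brings C3 onto it. The step needs C- over O-acylation, attack of C3 on an ester over conjugate attack at the styryl carbon C8, and ring closure over loss of methoxide from C1; O-acylation is reversible through methoxide, the enone is deactivated as part of the dienolate, and the same O6–Li–OMe chelate holds the C1–O bond orthogonal to the enolate pi system, so beta-elimination is stereoelectronically disfavoured.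

Step 5
Reactants: 10 methyl (1S,5Z)-2-hydroxy-5-[(2E)-1-hydroxy-3-phenylprop-2-en-1-ylidene]-1,3-dimethoxy-4-oxocyclopent-2-ene-1-carboxylate
Product: 11 methyl (1S,5Z)-5-[(2E)-1-hydroxy-3-phenylprop-2-en-1-ylidene]-1,2,3-trimethoxy-4-oxocyclopent-2-ene-1-carboxylate
Conditions: Me3SiCHN2 (1.05 equiv), toluene/MeOH, 0 °C
Reagents that add atoms: trimethylsilyldiazomethane, C[Si](C)(C)C=[N+]=[N-]
Why: O-methylation of a vinylogous acid by a diazoalkane, in which the free and most acidic O2–H protonates the reagent and is alkylated by the resulting methyldiazonium ion, while the O6–H···O4 hydrogen bond ties up the other two oxygens and C1, having no alpha-hydrogen, keeps its configuration.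

Compound list

1 | benzalacetone, (3E)-4-phenylbut-3-en-2-one | CC(=O)/C=C/c1ccccc1 | starting material
2 | methyl methoxyacetate | COCC(=O)OC | starting material
3 | lithium (3E)-4-phenylbuta-1,3-dien-2-olate, the lithium enolate of 1 (not isolated) | [Li+].[O-]C(=C)/C=C/c1ccccc1 | intermediate
4 | (5E)-1-methoxy-6-phenylhex-5-ene-2,4-dione | COCC(=O)CC(=O)/C=C/c1ccccc1 | intermediate
5 | dimethyl ketomalonate (dimethyl 2-oxopropanedioate) | COC(=O)C(=O)C(=O)OC | starting material
6 | dimethyl 2-hydroxy-2-[(5E)-1-methoxy-2,4-dioxo-6-phenylhex-5-en-3-yl]propanedioate, the carbinol, racemic at C5, bound to titanium in the flask (not isolated) | COCC(=O)C(C(=O)/C=C/c1ccccc1)C(O)(C(=O)OC)C(=O)OC | intermediate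
7 | dimethyl 2-[(5E)-1-methoxy-2,4-dioxo-6-phenylhex-5-en-3-ylidene]propanedioate | COCC(=O)C(=C(C(=O)OC)C(=O)OC)C(=O)/C=C/c1ccccc1 | intermediate
8 | dimethyl 2-methoxy-2-[(5E)-1-methoxy-2,4-dioxo-6-phenylhex-5-en-3-yl]propanedioate, drawn as the chelated (Z)-enol at C6 | COCC(=O)/C(=C(\O)/C=C/c1ccccc1)C(OC)(C(=O)OC)C(=O)OC | intermediate
9 | dilithium dienediolate of 8 (enolates C3=C4–O and C5=C6–O; C3 methoxy and O4 cis; not isolated) | [Li+].[Li+].CO/C=C(\[O-])C(=C([O-])/C=C/c1ccccc1)C(OC)(C(=O)OC)C(=O)OC | intermediate
10 | methyl (1S,5Z)-2-hydroxy-5-[(2E)-1-hydroxy-3-phenylprop-2-en-1-ylidene]-1,3-dimethoxy-4-oxocyclopent-2-ene-1-carboxylate | COC(=O)[C@@]1(OC)C(O)=C(OC)C(=O)/C1=C(O)/C=C/c1ccccc1 | intermediate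
11 | methyl (1S,5Z)-5-[(2E)-1-hydroxy-3-phenylprop-2-en-1-ylidene]-1,2,3-trimethoxy-4-oxocyclopent-2-ene-1-carboxylate | COC(=O)[C@@]1(OC)C(OC)=C(OC)C(=O)/C1=C(O)/C=C/c1ccccc1 | target

Total step count: 5. Longest linear sequence: 5 steps (1 → 4 → 7 → 8 → 10 → 11).

Steps most likely to fail

Step 4 (proposed new method). The closure may fail to tell the two enantiotopic esters apart, may lag behind loss of methoxide from C1 at the dianion stage (which would lead through an achiral cyclopentenedione), or may stall because of its enolendo geometry. The fallback uses known chemistry and sets out from 8. The ring is closed without stereocontrol under equilibrating conditions (NaOMe, MeOH, reflux), the classical base-mediated cyclisation of a 4-oxo ester to a cyclopentane-1,3-dione, in which any loss of methoxide from C1 is reversed by the solvent. This should give the racemic desmethyl cyclopentenone F1. Methylation as in step 5 should give the racemic target F2, and preparative chromatography on a chiral stationary phase (amylose tris(3,5-dimethylphenylcarbamate), supercritical CO2/MeOH) separates 11 from its (1R)-enantiomer F3. The route is rejoined at 11.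

Step 2. The condensation may stop at the carbinol stage or revert by retro-aldol cleavage, and the Lewis acid may trigger cyclisation or oligomerisation of the cross-conjugated dienone 7. The fallback sets out from 4 and 5 and separates C–C bond formation from elimination. Amine-catalysed aldol addition (Et3N cat., CH2Cl2, 0 °C) should give carbinol 6, this time isolated. SOCl2/pyridine at −20 °C converts it into the tertiary chlorosulfite F4, which loses SO2 and chloride by E1cB from the acidic C5–H. The route is rejoined at 7.

Step 5. Alkylation may take place at O4 or at the enol oxygen O6 instead of O2, may go on to a dimethyl ether, or may be accompanied by dipolar cycloaddition of the diazoalkane to the enone. The fallback sets out from 10 and forms the C2 enol ether under thermodynamic control by acid-catalysed enol etherification (MeOH, HC(OMe)3, TsOH cat., rt), the way cyclic 1,3-diones are converted into 3-alkoxy enones. No alkylating agent is present, the hydrogen-bonded C6 enol should not be etherified, and the isomer that keeps the C4 carbonyl in the chelate is expected to be the more stable one. The C1 methoxy group should not ionise, since the cation would be a cyclopentadienyl-type system with four pi electrons. The route is rejoined at 11; no compound outside the list is made (F0).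

Further compounds

F1 | step 4 | racemic methyl (5Z)-2-hydroxy-5-[(2E)-1-hydroxy-3-phenylprop-2-en-1-ylidene]-1,3-dimethoxy-4-oxocyclopent-2-ene-1-carboxylate | COC(=O)C1(OC)C(O)=C(OC)C(=O)/C1=C(O)/C=C/c1ccccc1
F2 | step 4 | racemic methyl (5Z)-5-[(2E)-1-hydroxy-3-phenylprop-2-en-1-ylidene]-1,2,3-trimethoxy-4-oxocyclopent-2-ene-1-carboxylate | COC(=O)C1(OC)C(OC)=C(OC)C(=O)/C1=C(O)/C=C/c1ccccc1
F3 | step 4 | methyl (1R,5Z)-5-[(2E)-1-hydroxy-3-phenylprop-2-en-1-ylidene]-1,2,3-trimethoxy-4-oxocyclopent-2-ene-1-carboxylate | COC(=O)[C@]1(OC)C(OC)=C(OC)C(=O)/C1=C(O)/C=C/c1ccccc1
F4 | step 2 | dimethyl 2-(chlorosulfinyloxy)-2-[(5E)-1-methoxy-2,4-dioxo-6-phenylhex-5-en-3-yl]propanedioate | COCC(=O)C(C(=O)/C=C/c1ccccc1)C(OS(=O)Cl)(C(=O)OC)C(=O)OC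
F0 | step 5 | none | none
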